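The constants were missing when the meeting opened, so it worked from the two earlier runs.

all flasks: starting material 0.050 M
- south: protic impurity 1.2 mM; capture agent 1 mM; temperature 32 °C; run made earlier
- west: protic impurity 5 mM; capture agent 1 mM; temperature 82 °C; run made earlier
- summer: protic impurity 2.50 mM; capture agent 1.00 mM; temperature 10 °C; time 3.0 min
- winter: protic impurity 2.50 mM; capture agent 1.00 mM; temperature 70 °C; time 3.0 min
- dusk: protic impurity 2.50 mM; capture agent 1.00 mM; temperature 100 °C; time 3.0 min
- spring: protic impurity 2.50 mM; capture agent 1.00 mM; temperature 40 °C; time 3.0 min

- south (time / s: open intermediate / %, target / %): 10.0: 0.4, 0; 15.0: 0.1, 0; 25.0: 0.5, 0.6; 40.0: 0.6, 0; 60.0: 0.9, 0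
- west (time / s: open intermediate / %, target / %): 10.0: 12.2, 0.5

(each reading ± 0.3 percentage points)

1. which flask leads in amount of open intermediate, in percent of the starting material charged ("all alike" within 1.5 percentage points) (summer / winter / dusk / spring / all alike)
2. how much open intermediate is there at the end, in percent of the starting material charged: summer
3. how much open intermediate is there at the end, in percent of the starting material charged: winter
4. how much open intermediate is there at the end, in percent of the starting material charged: dusk
5. how much open intermediate is there at the end, in percent of the starting material charged: spring



I argued that opening of starting material is the large thing and the drain from open intermediate is the correction. West shows target of 0.5 % beside open intermediate of 12.2 %, far less. So I proposed a first-order opening constant for each run, read from the material that had left starting material. South gives 1.51 × 10⁻⁴ s⁻¹ and west gives 0.0136 s⁻¹. Their ratio is 90.1. I named it the span factor, the growth of the opening constant from the south temperature to the west temperature. It carries the scatter of 0.3 percentage points on a south reading of 0.9 %.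

I assumed that the logarithm of the constant climbs evenly with temperature. I also assumed that protic impurity does not touch it, though the two runs differ in impurity. The opened share by the end then comes to 0.374 % in summer and 5.42 % in spring. I took these as my answers for those flasks. Winter has a constant of 0.00461 s⁻¹, so its opened share is 56.4 %. That is my estimate of what has opened in winter, and the gap between it and the open intermediate is the thing to watch. Dusk has a constant of 0.0687 s⁻¹, so nearly all of its starting material opens. I left dusk without a number.

The forecast's author held that “the free impurity is probably catalytic”. The forecast put summer at 6.5 %, spring at 20 %, winter at 33 % and dusk at 9 %, with winter leading. Its figures for summer and spring stand above mine.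

    starting material → open intermediate (k = 0.0682 s⁻¹, Ea = 91.0 kJ mol⁻¹)
    open intermediate ⇌ target (K = 0.750, k = 0.0441 s⁻¹, Ea = 104 kJ mol⁻¹, ΔH = 4.00 kJ mol⁻¹)
    open intermediate ⇌ isomer of the product (K = 2.40, k = 0.0233 s⁻¹, Ea = 111 kJ mol⁻¹, ΔH = −50.0 kJ mol⁻¹)
    starting material + protic impurity → quenched substrate (k = 209 M⁻¹ s⁻¹, Ea = 54.0 kJ mol⁻¹)
    open intermediate + capture agent → trapped intermediate (k = 0.846 M⁻¹ s⁻¹, Ea = 47.0 kJ mol⁻¹)
    (constants at 100 °C)

winter leads with 42.9 %, ahead of dusk at 23.1 %, spring at 4.09 % and summer at 0.105 %. The span factor of 90.1 gave winter an opened share of 56.4 %. At 3.00 min, winter holds 58.1 % as open intermediate, target, isomer of the product and trapped intermediate together. The same factor gave dusk its constant of 0.0687 s⁻¹, which puts starting material under 2.00 % of its charge at 0.949 min. Dusk reaches that point at 0.943 min.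

The readings come from a simulation for an exercise.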